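Ring B of the target (C5–C10), with its C8 methyl and the C4Me2 unit on C5, is a p-menthane, so (S)-carvone supplies ten carbons and the C5 configuration. The route rests on disconnecting C3–C4 of ring A. The cyclisation precursor is carvone made quaternary at C10, carrying a β methyl and an α 2-(methoxycarbonyl)allyl chain cis to the isopropenyl group. In one operation, hydrogen atom transfer turns the isopropenyl CH2 into the second C4 methyl. The tertiary C4 radical then closes ring A on the acrylate terminus and gives the cis-decalin with its quaternary C4. The activating ester is then excised and the enone is elaborated into the C6–C9 array.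

Key step: step 4

Assumption: the SMILES places H5 on the same (β) face as the C10 methyl, i.e. a cis-fused decalin (C5 epimer of the usual labdane/drimane series, called "5-epi" below); the route aims at 5β-H, 6α-OAc, 7β-OH, 8α-OH/8β-Me, 9β-side chain, 10β-Me (labdane numbering throughout, β = face of the C10 methyl).

Step 1
Reactants: 1 (S)-(+)-carvone; 2 2,3-dibromopropene
Product: 3 trans-6-(2-bromoallyl)carvone (CH2C(Br)=CH2 on C10, β, anti to the α-isopropenyl group on C5)
Conditions: LiN(i-Pr)2, THF, −78 °C; then 2, −78 → 0 °C
Reagents that add atoms: none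
Why: Kinetic α′-deprotonation gives the cross-conjugated lithium dienolate, which undergoes SN2 enolate alkylation at the allylic C–Br bond only (the vinylic bromide is inert) anti to the isopropenyl group; the new C10 centre is provisional because step 2 enolises it again.

Step 2
Reactants: 3 trans-6-(2-bromoallyl)carvone
Product: 4 6-(2-bromoallyl)-6-methylcarvone (C10 quaternary: methyl β, bromoallyl α and cis to the isopropenyl group)
Conditions: LiN(i-Pr)2, THF–DMPU, −78 °C; then MeI, −78 → 0 °C
Reagents that add atoms: methyl iodide, CI
Why: In this second enolate alkylation, A(1,2) strain with the C10 side chain forces the C5 isopropenyl group pseudoaxial, so MeI should reach C10 only from the opposite β face and fix the quaternary centre, while cold enolisation outruns dehydrobromination of the vinyl bromide.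

Step 3
Reactants: 4 6-(2-bromoallyl)-6-methylcarvone
Product: 5 cyclisation precursor, carvone with β-methyl and α-CH2C(=CH2)CO2Me on C10
Conditions: Pd(PPh3)4 (5 mol %), CO (5 bar), Et3N, MeOH–DMF, 65 °C
Reagents that add atoms: carbon monoxide, [C-]#[O+]; methanol, CO
Why: Heck-type alkoxycarbonylation (oxidative addition of the vinyl bromide to zerovalent palladium, CO insertion, methanolysis) unveils the base-sensitive acrylate only after both enolate steps; CO pressure and methanol as cosolvent should make acyl formation and capture faster than carbopalladation of the nearby isopropenyl group, and no stereocentre is touched.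

Step 4
Reactants: 5 cyclisation precursor
Product: 6 methyl 9-oxo-5-epi-11-nordrim-7-ene-2-carboxylate (cis-fused, 5β-H, 10β-Me, both C2 epimers)
Conditions: Fe(acac)3 (20 mol %), PhSiH3 (slow addition), degassed EtOH (0.01 M), 60 °C
Reagents that add atoms: none
Why: An iron hydride formed from Fe(acac)3 and PhSiH3 transfers a hydrogen atom to the CH2 terminus of the electron-neutral isopropenyl group, which creates the second C4 methyl and a nucleophilic tertiary radical at C4. This radical adds to the unsubstituted acrylate terminus C3, and the ester-stabilised C2 radical is reduced by divalent iron to the enolate and protonated by ethanol; the closest known reaction type is the iron-hydride reductive olefin coupling (a Giese addition started by hydrogen atom transfer), run here intramolecularly. Ring A closes 6-endo-trig, because the 5-exo alternative would attack the fully substituted, polarity-mismatched C2 and leave an unstabilised primary radical. The cis fusion (C5, C10) is inherited from 5, since only a chain cis to the C4 radical can be reached, and the one new centre C2 arises from uncontrolled protonation and is deleted in step 6. The step needs chemoselective hydrogen atom transfer: the neutral 1,1-disubstituted alkene is the best acceptor, while the trisubstituted C7=C8 enone reacts more slowly and is out of reach of C4 (only a four-membered ring or attack on the mismatched C8 would be possible). Degassing, high dilution and slow silane addition should suppress oxygen capture and premature reduction of the C4 radical.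

Step 5
Reactants: 6 methyl 9-oxo-5-epi-11-nordrim-7-ene-2-carboxylate
Product: 7 9-oxo-5-epi-11-nordrim-7-ene-2-carboxylic acid (both C2 epimers)
Conditions: LiOH, THF–MeOH–H2O, rt; then 1 M HCl
Reagents that add atoms: lithium hydroxide, [Li+].[OH-]
Why: This is a plain saponification of an unhindered secondary methyl ester; the enone has no α′-hydrogen (C10 is quaternary) and C5–H is not activated, so only the irrelevant C2 centre can epimerise.

Step 6
Reactants: 7 9-oxo-5-epi-11-nordrim-7-ene-2-carboxylic acid
Product: 9 5-epi-11-nordrim-7-en-9-one, via Barton ester 8 (not isolated)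
Conditions: 1-hydroxypyridine-2(1H)-thione, DCC, CH2Cl2, 0 °C, dark; then t-BuSH, hν (visible), rt
Reagents that add atoms: none
Why: In the Barton reductive decarboxylation the thiohydroxamate ester fragments in a light-driven radical chain to CO2 and the secondary C2 radical, which should abstract hydrogen from t-BuSH faster than it can add to the remote enone, so C2 becomes CH2 and both epimers converge on one compound.

Step 7
Reactants: 9 5-epi-11-nordrim-7-en-9-one
Product: 10 7β,8β-epoxy-5-epi-11-nordriman-9-one
Conditions: 30 % H2O2, NaOH (cat.), MeOH, 0 °C → rt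
Reagents that add atoms: hydrogen peroxide, OO
Why: In the Weitz–Scheffer nucleophilic epoxidation, hydroperoxide should add axially to C7 on the convex β face, anti to the C5–C4 bond as in carvone itself, and the enolate closes onto oxygen on the same face, which sets C7 (β-O) and, provisionally, C8.

Step 8
Reactants: 10 7β,8β-epoxy-5-epi-11-nordriman-9-one
Product: 12 5-epi-11-nordrim-8-en-7β-ol, via epoxy hydrazone 11 (not isolated)
Conditions: N2H4·H2O, AcOH (cat.), MeOH, 0 °C → rt
Reagents that add atoms: none
Why: In the Wharton transposition the hydrazone tautomerises and opens the epoxide at C8, and loss of N2 leaves C9–H and the C8=C9 double bond; the C7–O bond is never broken, so the 7β configuration is carried over.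

Step 9
Reactants: 12 5-epi-11-nordrim-8-en-7β-ol; 13 tributyl(iodomethyl)stannane
Product: 14 7β-(tributylstannylmethoxy)-5-epi-11-nordrim-8-ene
Conditions: KH, THF, 0 °C; then 13, rt
Reagents that add atoms: none
Why: This is a Williamson etherification of the potassium alkoxide with a reactive primary iodide, and C7 is not involved in bond breaking.

Step 10
Reactants: 14 7β-(tributylstannylmethoxy)-5-epi-11-nordrim-8-ene
Product: 17 11-O-TBS-5-epi-drimenol, via lithiomethyl ether 15 (not isolated), via lithium alkoxide 16 (not isolated)
Conditions: n-BuLi, THF, −78 °C; then TBSCl, DMPU, −78 °C → rt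
Reagents that add atoms: tert-butyldimethylsilyl chloride, CC(C)(C)[Si](C)(C)Cl
Why: In the Still–Wittig [2,3]-sigmatropic rearrangement, tin–lithium exchange gives the unstabilised α-alkoxy carbanion, which migrates suprafacially from the pseudoaxial 7β oxygen to the β face of C9 (open there because C1 is the pseudoaxial α substituent on C10); this sets C9 by 1,3-chirality transfer and moves the alkene to C7=C8, and the primary alkoxide is silylated in the same flask.

Step 11
Reactants: 17 11-O-TBS-5-epi-drimenol
Product: 18 11-(TBS-oxy)-5-epi-drim-7-en-6-one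
Conditions: dirhodium tetracaprolactamate Rh2(cap)4 (1 mol %), t-BuOOH (70 % aq.), ClCH2CH2Cl, 40 °C
Reagents that add atoms: tert-butyl hydroperoxide, CC(C)(C)OO
Why: This allylic C–H oxidation by the tert-butylperoxy radical should select the ring CH2 at C6, the only accessible secondary allylic site (C9–H is buried between C10 and the silyloxymethyl group, and the C8 methyl is primary); the base-free medium leaves the now enolisable C5–H configuration intact.

Step 12
Reactants: 18 11-(TBS-oxy)-5-epi-drim-7-en-6-one
Product: 19 11-(TBS-oxy)-5-epi-drim-7-en-6α-ol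
Conditions: NaBH4, CeCl3·7H2O, MeOH, −78 → −20 °C
Reagents that add atoms: none
Why: In the Luche 1,2-reduction, the conformer with C4 equatorial and C1 axial on ring B has the α face of C6 closed by the axial C1H2 and the concave fold of ring A, so hydride should arrive from the convex β face and give the 6α-alcohol, and the cold, nearly neutral medium avoids epimerisation at C5.

Step 13
Reactants: 19 11-(TBS-oxy)-5-epi-drim-7-en-6α-ol
Product: 20 6α-acetoxy-11-(TBS-oxy)-5-epi-drim-7-ene
Conditions: Ac2O, pyridine, DMAP (cat.), CH2Cl2, rt
Reagents that add atoms: acetic anhydride, CC(=O)OC(C)=O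
Why: DMAP-catalysed O-acylation of the only free hydroxyl group proceeds with retention at C6 and places the acetate while no other alcohol competes.

Step 14
Reactants: 20 6α-acetoxy-11-(TBS-oxy)-5-epi-drim-7-ene
Product: 21 6α-acetoxy-5-epi-drim-7-en-11-ol
Conditions: HF·pyridine, THF, 0 °C → rt
Reagents that add atoms: none
Why: Fluoride-driven desilylation of the primary silyl ether (formation of the strong Si–F bond) runs under mildly acidic conditions that should neither cleave nor shift the allylic acetate.

Step 15
Reactants: 21 6α-acetoxy-5-epi-drim-7-en-11-ol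
Product: 22 6α-acetoxy-5-epi-drim-7-en-11-al
Conditions: Dess–Martin periodinane, CH2Cl2, 0 °C → rt
Reagents that add atoms: none
Why: The Dess–Martin oxidation is base-free, so the β,γ-unsaturated aldehyde should be neither epimerised at C9 nor moved into conjugation, and acetic acid should not be eliminated.

Step 16
Reactants: 22 6α-acetoxy-5-epi-drim-7-en-11-al; 23 1-(triphenylphosphoranylidene)propan-2-one
Product: 24 (E)-6α-acetoxy-5-epi-14,15-dinorlabda-7,11-dien-13-one
Conditions: 23, toluene, 80 °C
Reagents that add atoms: none
Why: Wittig olefination with a keto-stabilised, almost non-basic ylide should give the E-enone, in the way α-cyclocitral is extended to α-ionone, without deprotonating C9–H.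

Step 17
Reactants: 24 (E)-6α-acetoxy-5-epi-14,15-dinorlabda-7,11-dien-13-one
Product: 25 (E)-6α-acetoxy-7β,8β-epoxy-5-epi-14,15-dinorlabd-11-en-13-one
Conditions: mCPBA, CH2Cl2, 0 °C
Reagents that add atoms: 3-chloroperoxybenzoic acid, O=C(OO)c1cccc(Cl)c1
Why: In the Prilezhaev epoxidation the electrophilic peracid selects the trisubstituted C7=C8 over the electron-poor enone alkene and should approach from the β face, because the bulky reagent is kept off the α face by the pseudoaxial 6α-acetate, the axial C1H2 and ring A; this sets 7β-O.

Step 18
Reactants: 25 (E)-6α-acetoxy-7β,8β-epoxy-5-epi-14,15-dinorlabd-11-en-13-one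
Product: 26 target, (E)-6α-acetoxy-7β,8α-dihydroxy-5-epi-14,15-dinorlabd-11-en-13-one
Conditions: HClO4 (cat.), THF–H2O, 0 °C
Reagents that add atoms: water, O
Why: In the acid-catalysed epoxide hydrolysis the protonated oxirane should open at the tertiary, cation-stabilising C8 (C7 is deactivated by the adjacent acetoxy group); the small nucleophile water is forced by the C8–O σ* geometry to enter from the α side in a trans-diaxial (Fürst–Plattner) sense, which inverts C8 to 8α-OH/8β-Me and retains 7β-OH.

Compound list
1 | (S)-(+)-carvone | CC1=CC[C@@H](CC1=O)C(C)=C | starting material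
2 | 2,3-dibromopropene | C=C(Br)CBr | starting material
3 | trans-6-(2-bromoallyl)carvone | O=C1C(C)=CC[C@H](C(C)=C)[C@H]1CC(Br)=C | intermediate
4 | 6-(2-bromoallyl)-6-methylcarvone (methyl β, bromoallyl α) | O=C1C(C)=CC[C@H](C(C)=C)[C@]1(C)CC(Br)=C | intermediate
5 | cyclisation precursor, 6-[2-(methoxycarbonyl)allyl]-6-methylcarvone (chain cis to isopropenyl) | O=C1C(C)=CC[C@H](C(C)=C)[C@]1(C)CC(=C)C(=O)OC | intermediate
6 | methyl 9-oxo-5-epi-11-nordrim-7-ene-2-carboxylate (both C2 epimers) | O=C1C(C)=CC[C@@H]2C(C)(C)CC(C(=O)OC)C[C@@]21C | intermediate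
7 | 9-oxo-5-epi-11-nordrim-7-ene-2-carboxylic acid (both C2 epimers) | O=C1C(C)=CC[C@@H]2C(C)(C)CC(C(=O)O)C[C@@]21C | intermediate
8 | Barton ester of 7 (2-thioxopyridin-1-yl ester) | O=C1C(C)=CC[C@@H]2C(C)(C)CC(C(=O)ON3C=CC=CC3=S)C[C@@]21C | intermediate
9 | 5-epi-11-nordrim-7-en-9-one | O=C1C(C)=CC[C@@H]2C(C)(C)CCC[C@@]21C | intermediate
10 | 7β,8β-epoxy-5-epi-11-nordriman-9-one | O=C1[C@@]3(C)O[C@H]3C[C@@H]2C(C)(C)CCC[C@@]21C | intermediate
11 | hydrazone of 10 | NN=C1[C@@]3(C)O[C@H]3C[C@@H]2C(C)(C)CCC[C@@]21C | intermediate
12 | 5-epi-11-nordrim-8-en-7β-ol | C1=C(C)[C@@H](O)C[C@@H]2C(C)(C)CCC[C@@]21C | intermediate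
13 | tributyl(iodomethyl)stannane | CCCC[Sn](CCCC)(CCCC)CI | starting material
14 | 7β-(tributylstannylmethoxy)-5-epi-11-nordrim-8-ene | C1=C(C)[C@@H](OC[Sn](CCCC)(CCCC)CCCC)C[C@@H]2C(C)(C)CCC[C@@]21C | intermediate
15 | 7β-(lithiomethoxy)-5-epi-11-nordrim-8-ene | C1=C(C)[C@@H](OC[Li])C[C@@H]2C(C)(C)CCC[C@@]21C | intermediate
16 | lithium alkoxide of 5-epi-drimenol (9β-CH2OLi) | [Li]OC[C@H]1C(C)=CC[C@@H]2C(C)(C)CCC[C@@]21C | intermediate
17 | 11-O-TBS-5-epi-drimenol | CC(C)(C)[Si](C)(C)OC[C@H]1C(C)=CC[C@@H]2C(C)(C)CCC[C@@]21C | intermediate
18 | 11-(TBS-oxy)-5-epi-drim-7-en-6-one | CC(C)(C)[Si](C)(C)OC[C@H]1C(C)=CC(=O)[C@@H]2C(C)(C)CCC[C@@]21C | intermediate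
19 | 11-(TBS-oxy)-5-epi-drim-7-en-6α-ol | CC(C)(C)[Si](C)(C)OC[C@H]1C(C)=C[C@H](O)[C@@H]2C(C)(C)CCC[C@@]21C | intermediate
20 | 6α-acetoxy-11-(TBS-oxy)-5-epi-drim-7-ene | CC(C)(C)[Si](C)(C)OC[C@H]1C(C)=C[C@H](OC(C)=O)[C@@H]2C(C)(C)CCC[C@@]21C | intermediate
21 | 6α-acetoxy-5-epi-drim-7-en-11-ol | OC[C@H]1C(C)=C[C@H](OC(C)=O)[C@@H]2C(C)(C)CCC[C@@]21C | intermediate
22 | 6α-acetoxy-5-epi-drim-7-en-11-al | O=C[C@H]1C(C)=C[C@H](OC(C)=O)[C@@H]2C(C)(C)CCC[C@@]21C | intermediate
23 | 1-(triphenylphosphoranylidene)propan-2-one | CC(=O)C=P(c1ccccc1)(c1ccccc1)c1ccccc1 | starting material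
24 | (E)-6α-acetoxy-5-epi-14,15-dinorlabda-7,11-dien-13-one | CC(=O)/C=C/[C@H]1C(C)=C[C@H](OC(C)=O)[C@@H]2C(C)(C)CCC[C@@]21C | intermediate
25 | (E)-6α-acetoxy-7β,8β-epoxy-5-epi-14,15-dinorlabd-11-en-13-one | CC(=O)/C=C/[C@H]1[C@@]3(C)O[C@H]3[C@H](OC(C)=O)[C@@H]2C(C)(C)CCC[C@@]21C | intermediate
26 | CNP0136046.2, (E)-6α-acetoxy-7β,8α-dihydroxy-5-epi-14,15-dinorlabd-11-en-13-one | CC(=O)/C=C/[C@H]1[C@](C)(O)[C@@H](O)[C@H](OC(C)=O)[C@@H]2C(C)(C)CCC[C@@]21C | target

Total step count: 18. Longest linear sequence: 18 steps from (S)-(+)-carvone (fully linear).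

Steps most likely to fail

Step 4. Hydrogen atom transfer may go astray, to the acrylate or the enone. The C4 radical may also be quenched by a second hydrogen atom before it cyclises. The fallback sets out from 5. HBr in AcOH at 0 °C should add in the Markovnikov sense to the isopropenyl group only, as in the formation of carvone hydrobromide, and give the tertiary bromide F1. Slow addition of Bu3SnH with AIBN in refluxing benzene then generates the same C4 radical by bromine abstraction, so no metal hydride meets the acrylate or the enone. The tin-hydride Giese closure (6-endo) comes back to the route at 6.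

Step 8. Condensation of hydrazine with the C9 carbonyl, which lies between two fully substituted carbons, may be too slow, so that nucleophilic opening of the epoxide by hydrazine takes over. The fallback sets out from 10. NaBH4 in MeOH should reduce the ketone to the epoxy alcohol F2; either C9 epimer serves. 1,1'-Thiocarbonyldiimidazole with DMAP converts it into the imidazolylthiocarbonate F3. Bu3SnH with AIBN then forms the C9 radical, whose oxiranylcarbinyl fragmentation cleaves C8–O. The resulting 7β-alkoxy radical takes up hydrogen. This radical counterpart of the transposition comes back to the route at 12.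

Step 18. Ionisation at C8 may be followed by proton loss from C9, driven by conjugation with the enone. Participation or migration of the neighbouring acetate may also replace capture of water. The fallback sets out from 21 and installs the diol before the enone exists.
- VO(acac)2 with t-BuOOH, directed by the homoallylic 9β-CH2OH, should give the epoxy alcohol F4 from the β face.
- Dilute HClO4 in aqueous THF opens it at C8 to the triol monoacetate F5.
- TEMPO with PhI(OAc)2 oxidises only the primary alcohol to the hydroxy aldehyde F6. The equatorial 7β-OH is too far from C11 for lactol formation.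
- Wittig olefination with 23 comes back to the route at 26.

Further compounds
F1 | step 4 | tertiary bromide, 5 with C(CH3)2Br in place of the isopropenyl group | O=C1C(C)=CC[C@H](C(C)(C)Br)[C@]1(C)CC(=C)C(=O)OC
F2 | step 8 | 7β,8β-epoxy-5-epi-11-nordriman-9-ol (either C9 epimer) | OC1[C@@]3(C)O[C@H]3C[C@@H]2C(C)(C)CCC[C@@]21C
F3 | step 8 | O-(7β,8β-epoxy-5-epi-11-nordriman-9-yl) imidazole-1-carbothioate | S=C(OC1[C@@]3(C)O[C@H]3C[C@@H]2C(C)(C)CCC[C@@]21C)n1ccnc1
F4 | step 18 | 6α-acetoxy-7β,8β-epoxy-5-epi-driman-11-ol | OC[C@H]1[C@@]3(C)O[C@H]3[C@H](OC(C)=O)[C@@H]2C(C)(C)CCC[C@@]21C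
F5 | step 18 | 6α-acetoxy-5-epi-drimane-7β,8α,11-triol | OC[C@H]1[C@](C)(O)[C@@H](O)[C@H](OC(C)=O)[C@@H]2C(C)(C)CCC[C@@]21C
F6 | step 18 | 6α-acetoxy-7β,8α-dihydroxy-5-epi-driman-11-al | O=C[C@H]1[C@](C)(O)[C@@H](O)[C@H](OC(C)=O)[C@@H]2C(C)(C)CCC[C@@]21C
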